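Ring C, a hexasubstituted 11,14-hydroquinone with methoxy at C12 and isopropyl at C13, is disconnected from ring B at C9–C11 and C8–C14. A C9 vinyllithium on ring B, released from its trimethylstannane, should add to 3-isopropyl-4-methoxycyclobutenedione; heating the adduct opens the four-membered ring to a dienylketene that closes onto C8 and aromatises, so all six arene substituents arrive in one operation. The precursor is a cyclohexenylstannane from (R)-carvone in which C5 (isopropenyl) and quaternary C10 (methyl, allyl) are already set, with a temporary C7 silyl ether. The allyl group later becomes the C1–C3 acid chain and C7 the ketone.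

Key step: step 8

Assumption: abietane numbering is used for ring B/C compounds (C10 quaternary, C5 isopropenyl-bearing CH, C7 oxygenated carbon, arene C8, C9, C11–C14), and the Grignard reagents, hexamethylditin and 9-BBN are bought as such.

Step 1
Reactants: 1 (R)-carvone
Product: 4 (1R)-4-methyl-5-oxocyclohex-3-en-1-yl acetate, via methoxy hydroperoxide 2 (not isolated), via peracetate 3 (not isolated)
Conditions: O3, CH2Cl2/MeOH, −78 °C; then Ac2O, Et3N, DMAP (cat.), CH2Cl2, 0 °C → rt
Reagents that add atoms: ozone, [O-][O+]=O; methanol, CO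
Why: Ozonolysis in methanol cleaves the electron-rich isopropenyl alkene ahead of the enone and traps the carbonyl oxide as 2, and acetylation to 3 triggers a Criegee rearrangement in which the ring carbon migrates to oxygen with retention, so the (R) centre is kept and the old C(CH3) unit becomes the acetyl group.

Step 2
Reactants: 4 (1R)-4-methyl-5-oxocyclohex-3-en-1-yl acetate
Product: 5 (5R)-5-hydroxy-2-methylcyclohex-2-en-1-one
Conditions: K2CO3 (cat.), MeOH, 0 °C
Reagents that add atoms: none
Why: Carbonate-catalysed transesterification with methanol removes the acetate, and the low temperature should suppress β-elimination of the β-hydroxy enone; the stereocentre is untouched.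

Step 3
Reactants: 5 (5R)-5-hydroxy-2-methylcyclohex-2-en-1-one
Product: 6 (5R)-5-(tert-butyldimethylsilyloxy)-2-methylcyclohex-2-en-1-one
Conditions: TBSCl, imidazole, DMF, rt
Reagents that add atoms: tert-butyldimethylsilyl chloride, CC(C)(C)[Si](C)(C)Cl
Why: Imidazole-promoted silylation of the secondary alcohol gives the robust silyl ether that steers the conjugate addition and later marks C7.

Step 4
Reactants: 6 (5R)-5-(tert-butyldimethylsilyloxy)-2-methylcyclohex-2-en-1-one, 7 isopropenylmagnesium bromide, 8 allyl bromide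
Product: 10 (2S,3S,5R)-2-allyl-5-(tert-butyldimethylsilyloxy)-2-methyl-3-(prop-1-en-2-yl)cyclohexan-1-one, via bromomagnesium enolate 9 (not isolated)
Conditions: 7, CuBr·SMe2 (10 mol %), THF, −40 °C; then 8, HMPA, −40 °C → rt
Reagents that add atoms: isopropenylmagnesium bromide (7), C=C(C)[Mg]Br; allyl bromide (8), C=CCBr
Why: Copper-catalysed conjugate addition of the Grignard reagent should occur by axial attack anti to the silyloxy group (isopropenyl centre trans to OTBS), and the regiospecific enolate 9 is then C-allylated anti to the neighbouring isopropenyl group, which sets the quaternary centre with allyl trans and methyl cis to isopropenyl (tandem conjugate addition–enolate alkylation).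

Step 5
Reactants: 10 (2S,3S,5R)-2-allyl-5-(tert-butyldimethylsilyloxy)-2-methyl-3-(prop-1-en-2-yl)cyclohexan-1-one
Product: 12 (3R,5S,6S)-6-allyl-3-(tert-butyldimethylsilyloxy)-6-methyl-5-(prop-1-en-2-yl)cyclohex-1-en-1-yl trifluoromethanesulfonate, via potassium enolate 11 (not isolated)
Conditions: KN(SiMe3)2, THF, −78 °C; then N-(5-chloro-2-pyridyl)triflimide, −78 °C; aq NH4Cl
Reagents that add atoms: N-(5-chloropyridin-2-yl)bis(trifluoromethanesulfonyl)imide, O=S(=O)(N(c1ccc(Cl)cn1)S(=O)(=O)C(F)(F)F)C(F)(F)F
Why: The ketone can enolise only toward its CH2 side, and the kinetic enolate 11 should be O-sulfonylated at −78 °C faster than it can expel the β-silyloxy group (enolate triflation).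

Step 6
Reactants: 12 (3R,5S,6S)-6-allyl-3-(tert-butyldimethylsilyloxy)-6-methyl-5-(prop-1-en-2-yl)cyclohex-1-en-1-yl trifluoromethanesulfonate
Product: 13 (3R,5S,6S)-6-allyl-3-(tert-butyldimethylsilyloxy)-6-methyl-5-(prop-1-en-2-yl)-1-(trimethylstannyl)cyclohex-1-ene
Conditions: Me3SnSnMe3, Pd(PPh3)4 (5 mol %), LiCl, THF, 65 °C
Reagents that add atoms: hexamethylditin, C[Sn](C)(C)[Sn](C)(C)C
Why: Zerovalent palladium inserts into the C–OTf bond, and transmetalation with the distannane followed by reductive elimination gives the alkenylstannane (palladium-catalysed stannylation of an enol triflate, a Stille-type coupling); the isolated alkenes and the silyl ether are spectators.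

Step 7
Reactants: 14 dimethyl squarate, 15 isopropylmagnesium chloride
Product: 17 3-isopropyl-4-methoxycyclobut-3-ene-1,2-dione, via carbinol adduct 16 (not isolated)
Conditions: 15, THF, −78 °C; then 12 M HCl, CH2Cl2, rt
Reagents that add atoms: isopropylmagnesium chloride (15), CC(C)[Mg]Cl; water, O
Why: The Grignard reagent adds 1,2 to one squarate carbonyl, and acid ionises the tertiary carbinol of 16 to a methoxy-stabilised cyclobutenyl cation that is hydrolysed with loss of methanol, the standard conversion of a squarate ester into a 3-alkyl-4-alkoxycyclobutenedione.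

Step 8
Reactants: 13 (3R,5S,6S)-6-allyl-3-(tert-butyldimethylsilyloxy)-6-methyl-5-(prop-1-en-2-yl)-1-(trimethylstannyl)cyclohex-1-ene, 17 3-isopropyl-4-methoxycyclobut-3-ene-1,2-dione
Product: 22 ring B/C hydroquinone (5S,7R,10S; 7-OTBS, 10-allyl, 11,14-diol, 12-OMe, 13-isopropyl), via vinyllithium 18 (not isolated), via hydroxycyclobutenone adduct 19 (not isolated), via dienylketene 20 (not isolated), via cyclohexadienone 21 (not isolated)
Conditions: MeLi, THF, −78 → −20 °C; then 17, THF, −78 °C; aq NH4Cl; then PhMe (degassed), 110 °C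
Reagents that add atoms: none
Why: Tin–lithium exchange with MeLi (driven by formation of Me4Sn) gives the C9 vinyllithium 18, which adds 1,2 to the ketone-like carbonyl of 17, the one flanked by the methoxy-bearing carbon, forming C9–C11; on heating, adduct 19 undergoes conrotatory 4π ring opening with the hydroxyl turning outward, so the alkenyl group lies cis to the ketene in 20. Thermal disrotatory 6π electrocyclisation of 20 then joins the ketene carbon to C8 (C8–C14), closing the six-membered carbocyclic ring C, and enolisation of dienone 21 gives aromatic hydroquinone 22. The closest known reaction type is the Moore rearrangement, the thermal ring expansion of 4-alkenyl-4-hydroxycyclobutenones made from alkenyllithiums and squarate-derived cyclobutenediones. No lasting stereocentre is created, since the carbinol carbon and C8 both end up sp2, and C5, C7 and C10 are spectators. The step needs regioselective carbonyl addition, which the substrate secures because the other carbonyl is deactivated as a vinylogous ester by the methoxy group, so methoxy ends at C12 and isopropyl at C13; closure can only occur at C8, whose hydrogen allows aromatisation.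

Step 9
Reactants: 22 ring B/C hydroquinone
Product: 23 hydroquinone diacetate (5S,7R,10S; 11,14-di-OAc, 7-OTBS, 10-allyl)
Conditions: Ac2O, Et3N, DMAP (cat.), CH2Cl2, rt
Reagents that add atoms: acetic anhydride, CC(=O)OC(C)=O
Why: DMAP-catalysed acylation converts both hindered phenols into acetates, which protects the hydroquinone from air and from the later oxidants.

Step 10
Reactants: 23 hydroquinone diacetate
Product: 25 primary alcohol (5S,7R,10S; 10-(3-hydroxypropyl), 11,14-di-OAc, 7-OTBS), via alkylborane 24 (not isolated)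
Conditions: 9-BBN, THF, 0 °C → rt; then 30% H2O2, aq NaOAc, 0 °C → rt
Reagents that add atoms: hydrogen peroxide, OO
Why: 9-BBN should add anti-Markovnikov to the monosubstituted allyl alkene far faster than to the hindered 1,1-disubstituted isopropenyl group, and acetate-buffered peroxide oxidises the C–B bond without hydrolysing the aryl acetates (hydroboration–oxidation).

Step 11
Reactants: 25 primary alcohol
Product: 26 diol (5S,7R,10S; 7-OH, 10-(3-hydroxypropyl), 11,14-di-OAc)
Conditions: Et3N·3HF, THF/MeCN, rt → 40 °C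
Reagents that add atoms: none
Why: Fluoride cleaves the Si–O bond under weakly acidic conditions that should neither shift the neighbouring acetyl group nor add HF to the isopropenyl alkene (desilylation).

Step 12
Reactants: 26 diol
Product: 27 keto acid diacetate (5S,10S; 7-oxo, C3 carboxylic acid, 11,14-di-OAc)
Conditions: CrO3, H2SO4, acetone/H2O, 0 °C
Reagents that add atoms: water, O
Why: The Jones oxidation should take the primary alcohol to the carboxylic acid and the benzylic alcohol to the aryl ketone in one operation, while the acetates keep the hydroquinone from being oxidised and the isopropenyl group is left alone at 0 °C; the temporary C7 centre disappears.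

Step 13
Reactants: 27 keto acid diacetate
Product: 28 CNP0249049.1, 3-[(1S,2S)-5,8-dihydroxy-7-methoxy-1-methyl-4-oxo-6-(propan-2-yl)-2-(prop-1-en-2-yl)-1,2,3,4-tetrahydronaphthalen-1-yl]propanoic acid
Conditions: K2CO3, MeOH (degassed), rt; then 1 M HCl
Reagents that add atoms: none
Why: Carbonate-mediated methanolysis of the two aryl acetates (transesterification) releases the hydroquinone, exclusion of oxygen keeps it from oxidising to the quinone, and neither C5 nor C10 can epimerise.

Compound list
1 | (R)-carvone | CC1=CC[C@@H](C(C)=C)CC1=O | starting material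
2 | (5R)-5-(1-hydroperoxy-1-methoxyethyl)-2-methylcyclohex-2-en-1-one (peroxy carbon unspecified) | CC1=CC[C@@H](C(C)(OC)OO)CC1=O | intermediate (not isolated)
3 | (5R)-5-[1-(acetylperoxy)-1-methoxyethyl]-2-methylcyclohex-2-en-1-one | CC1=CC[C@@H](C(C)(OC)OOC(C)=O)CC1=O | intermediate (not isolated)
4 | (1R)-4-methyl-5-oxocyclohex-3-en-1-yl acetate | CC1=CC[C@@H](OC(C)=O)CC1=O | intermediate
5 | (5R)-5-hydroxy-2-methylcyclohex-2-en-1-one | CC1=CC[C@@H](O)CC1=O | intermediate
6 | (5R)-5-(tert-butyldimethylsilyloxy)-2-methylcyclohex-2-en-1-one | CC1=CC[C@@H](O[Si](C)(C)C(C)(C)C)CC1=O | intermediate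
7 | isopropenylmagnesium bromide | C=C(C)[Mg]Br | starting material
8 | allyl bromide | C=CCBr | starting material
9 | bromomagnesium (3S,5R)-5-(tert-butyldimethylsilyloxy)-2-methyl-3-(prop-1-en-2-yl)cyclohex-1-en-1-olate | C=C(C)[C@@H]1C[C@@H](O[Si](C)(C)C(C)(C)C)CC(O[Mg]Br)=C1C | intermediate (not isolated)
10 | (2S,3S,5R)-2-allyl-5-(tert-butyldimethylsilyloxy)-2-methyl-3-(prop-1-en-2-yl)cyclohexan-1-one | C=C(C)[C@@H]1C[C@@H](O[Si](C)(C)C(C)(C)C)CC(=O)[C@@]1(C)CC=C | intermediate
11 | potassium enolate of 10 (enolised toward the CH2 side) | C=C(C)[C@@H]1C[C@@H](O[Si](C)(C)C(C)(C)C)C=C([O-])[C@@]1(C)CC=C.[K+] | intermediate (not isolated)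
12 | (3R,5S,6S)-6-allyl-3-(tert-butyldimethylsilyloxy)-6-methyl-5-(prop-1-en-2-yl)cyclohex-1-en-1-yl trifluoromethanesulfonate | C=C(C)[C@@H]1C[C@@H](O[Si](C)(C)C(C)(C)C)C=C(OS(=O)(=O)C(F)(F)F)[C@@]1(C)CC=C | intermediate
13 | (3R,5S,6S)-6-allyl-3-(tert-butyldimethylsilyloxy)-6-methyl-5-(prop-1-en-2-yl)-1-(trimethylstannyl)cyclohex-1-ene | C=C(C)[C@@H]1C[C@@H](O[Si](C)(C)C(C)(C)C)C=C([Sn](C)(C)C)[C@@]1(C)CC=C | intermediate
14 | dimethyl squarate (3,4-dimethoxycyclobut-3-ene-1,2-dione) | COC1=C(OC)C(=O)C1=O | starting material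
15 | isopropylmagnesium chloride | CC(C)[Mg]Cl | starting material
16 | 4-hydroxy-2,3-dimethoxy-4-(propan-2-yl)cyclobut-2-en-1-one (racemic) | COC1=C(OC)C(O)(C(C)C)C1=O | intermediate (not isolated)
17 | 3-isopropyl-4-methoxycyclobut-3-ene-1,2-dione | COC1=C(C(C)C)C(=O)C1=O | intermediate
18 | C9 vinyllithium, [(3R,5S,6S)-6-allyl-3-(tert-butyldimethylsilyloxy)-6-methyl-5-(prop-1-en-2-yl)cyclohex-1-en-1-yl]lithium | C=C(C)[C@@H]1C[C@@H](O[Si](C)(C)C(C)(C)C)C=C([Li])[C@@]1(C)CC=C | intermediate (not isolated)
19 | 4-hydroxy-3-methoxy-2-isopropyl-4-[ring B cyclohexenyl]cyclobut-2-en-1-one (carbinol carbon unspecified) | C=C(C)[C@@H]1C[C@@H](O[Si](C)(C)C(C)(C)C)C=C(C2(O)C(OC)=C(C(C)C)C2=O)[C@@]1(C)CC=C | intermediate (not isolated)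
20 | dienylketene from ring opening of 19 (C9 cis to the ketene-bearing carbon) | C=C(C)[C@@H]1C[C@@H](O[Si](C)(C)C(C)(C)C)C=C(/C(O)=C(OC)\C(C(C)C)=C=O)[C@@]1(C)CC=C | intermediate (not isolated)
21 | cyclohexa-2,4-dienone from 6π closure (C8 sp3, unspecified) | C=C(C)[C@@H]1C[C@@H](O[Si](C)(C)C(C)(C)C)C2C(=O)C(C(C)C)=C(OC)C(O)=C2[C@@]1(C)CC=C | intermediate (not isolated)
22 | (5S,6S,8R)-5-allyl-8-(tert-butyldimethylsilyloxy)-3-methoxy-5-methyl-2-(propan-2-yl)-6-(prop-1-en-2-yl)-5,6,7,8-tetrahydronaphthalene-1,4-diol (abietane 5S,7R,10S) | C=C(C)[C@@H]1C[C@@H](O[Si](C)(C)C(C)(C)C)c2c(O)c(C(C)C)c(OC)c(O)c2[C@@]1(C)CC=C | intermediate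
23 | 11,14-diacetate of 22 | C=C(C)[C@@H]1C[C@@H](O[Si](C)(C)C(C)(C)C)c2c(OC(C)=O)c(C(C)C)c(OC)c(OC(C)=O)c2[C@@]1(C)CC=C | intermediate
24 | B-alkyl-9-borabicyclo[3.3.1]nonane from 23 (boron on the terminal chain carbon C3) | C=C(C)[C@@H]1C[C@@H](O[Si](C)(C)C(C)(C)C)c2c(OC(C)=O)c(C(C)C)c(OC)c(OC(C)=O)c2[C@@]1(C)CCCB3C4CCCC3CCC4 | intermediate (not isolated)
25 | 10-(3-hydroxypropyl) diacetate, 7-OTBS (abietane 5S,7R,10S) | C=C(C)[C@@H]1C[C@@H](O[Si](C)(C)C(C)(C)C)c2c(OC(C)=O)c(C(C)C)c(OC)c(OC(C)=O)c2[C@@]1(C)CCCO | intermediate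
26 | 7-hydroxy-10-(3-hydroxypropyl) diacetate (abietane 5S,7R,10S) | C=C(C)[C@@H]1C[C@@H](O)c2c(OC(C)=O)c(C(C)C)c(OC)c(OC(C)=O)c2[C@@]1(C)CCCO | intermediate
27 | 7-oxo C3 carboxylic acid, 11,14-diacetate (abietane 5S,10S) | C=C(C)[C@@H]1CC(=O)c2c(OC(C)=O)c(C(C)C)c(OC)c(OC(C)=O)c2[C@@]1(C)CCC(=O)O | intermediate
28 | CNP0249049.1, 3-[(1S,2S)-5,8-dihydroxy-7-methoxy-1-methyl-4-oxo-6-(propan-2-yl)-2-(prop-1-en-2-yl)-1,2,3,4-tetrahydronaphthalen-1-yl]propanoic acid | C=C(C)[C@@H]1CC(=O)c2c(O)c(C(C)C)c(OC)c(O)c2[C@@]1(C)CCC(=O)O | target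

Total step count: 13. Longest linear sequence: 12 steps (steps 1–6 and 8–13, from (R)-carvone); step 7 is the one-step side branch.

Steps most likely to fail

Step 8. The hindered, strongly basic C9 lithium reagent may take a proton from the dione (isopropyl methine) instead of adding to the carbonyl, and the unprotected carbinol may divert on heating (retro-addition, trapping of the ketene by the hydroxyl) or the free hydroquinone may air-oxidise. The fallback changes the carbanion source and metal and runs the rearrangement on a protected carbinol in separate operations. It sets out from stannane 13: iododestannylation (I2, CH2Cl2, 0 °C) should give the vinyl iodide F1. Iodine–lithium exchange (t-BuLi, Et2O, −78 °C) and transmetalation with CeCl3 give a far less basic organocerium reagent that adds to 17. Adduct 19 is then isolated and capped (Me3SiCl, imidazole) as the trimethylsilyl ether F2. Thermolysis of F2 (xylene, 140 °C) should give, by the same electrocyclic cascade, the 11-O-trimethylsilyl aryl ether F3, and brief methanolysis (citric acid, MeOH) comes back to the route at hydroquinone 22.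

Step 4. C-alkylation of the congested magnesium enolate may be sluggish, so that proton transfer, O-allylation, enolate equilibration with loss of the β-silyloxy group, or erosion of facial selectivity at C10 compete. The fallback sets out from enone 6: the same copper-catalysed conjugate addition is run, but enolate 9 is trapped on oxygen with allyl chloroformate to give the allyl enol carbonate F4. Pd(PPh3)4 (cat., THF, rt) then effects decarboxylative allylation (Tsuji allylation). This regenerates the enolate regiospecifically next to a π-allylpalladium cation and should deliver the allyl group anti to the isopropenyl group, coming back to the route at ketone 10.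

Step 10. The aryl acetates may hydrolyse during peroxide oxidation of the borane (with air oxidation to the quinone following), and hydroboration of the isopropenyl group may compete. The fallback moves the hydroboration ahead of arene construction, where no base-sensitive group is present. It sets out from enol triflate 12: 9-BBN, then NaBO3·4H2O, should give the primary alcohol F5, which is silylated (TBSCl, imidazole) to the bis-silyl ether F6. Stannylation as in step 6 gives the stannane F7, which is taken through the step 8 sequence with 17 to the hydroquinone F8 and acetylated as in step 9 to the diacetate F9. Et3N·3HF then removes both silyl groups and comes back to the route at diol 26.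

Further compounds
F1 | step 8 | (3R,5S,6S)-6-allyl-3-(tert-butyldimethylsilyloxy)-1-iodo-6-methyl-5-(prop-1-en-2-yl)cyclohex-1-ene | C=C(C)[C@@H]1C[C@@H](O[Si](C)(C)C(C)(C)C)C=C(I)[C@@]1(C)CC=C
F2 | step 8 | trimethylsilyl ether of adduct 19 | C=C(C)[C@@H]1C[C@@H](O[Si](C)(C)C(C)(C)C)C=C(C2(O[Si](C)(C)C)C(OC)=C(C(C)C)C2=O)[C@@]1(C)CC=C
F3 | step 8 | 11-O-trimethylsilyl ether of hydroquinone 22 | C=C(C)[C@@H]1C[C@@H](O[Si](C)(C)C(C)(C)C)c2c(O)c(C(C)C)c(OC)c(O[Si](C)(C)C)c2[C@@]1(C)CC=C
F4 | step 4 | allyl (3S,5R)-5-(tert-butyldimethylsilyloxy)-2-methyl-3-(prop-1-en-2-yl)cyclohex-1-en-1-yl carbonate | C=C(C)[C@@H]1C[C@@H](O[Si](C)(C)C(C)(C)C)CC(OC(=O)OCC=C)=C1C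
F5 | step 10 | enol triflate with 6-(3-hydroxypropyl) chain | C=C(C)[C@@H]1C[C@@H](O[Si](C)(C)C(C)(C)C)C=C(OS(=O)(=O)C(F)(F)F)[C@@]1(C)CCCO
F6 | step 10 | enol triflate with 6-[3-(tert-butyldimethylsilyloxy)propyl] chain | C=C(C)[C@@H]1C[C@@H](O[Si](C)(C)C(C)(C)C)C=C(OS(=O)(=O)C(F)(F)F)[C@@]1(C)CCCO[Si](C)(C)C(C)(C)C
F7 | step 10 | trimethylstannane with 6-[3-(tert-butyldimethylsilyloxy)propyl] chain | C=C(C)[C@@H]1C[C@@H](O[Si](C)(C)C(C)(C)C)C=C([Sn](C)(C)C)[C@@]1(C)CCCO[Si](C)(C)C(C)(C)C
F8 | step 10 | ring B/C hydroquinone with 7-OTBS and 10-[3-(tert-butyldimethylsilyloxy)propyl] | C=C(C)[C@@H]1C[C@@H](O[Si](C)(C)C(C)(C)C)c2c(O)c(C(C)C)c(OC)c(O)c2[C@@]1(C)CCCO[Si](C)(C)C(C)(C)C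
F9 | step 10 | 11,14-diacetate of F8 | C=C(C)[C@@H]1C[C@@H](O[Si](C)(C)C(C)(C)C)c2c(OC(C)=O)c(C(C)C)c(OC)c(OC(C)=O)c2[C@@]1(C)CCCO[Si](C)(C)C(C)(C)C
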